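## Retrosynthetic overview

1. The last C–C bond (C1'=C2' of the ethylene linker) comes from a Horner–Wadsworth–Emmons union of a ring phosphonate (11 skeletal atoms) with a dioxane aldehyde ester (14 skeletal atoms); diimide then saturates only the new alkene.
2. Ring phosphonate: cyclohexane-1,3-dione → vinylogous ester → gem-dimethylation → Peterson methylenation → γ-bromination with carbonyl transposition → Arbuzov.
3. Dioxane aldehyde: the 1,2-dioxane closes by 6-exo SN2 attack of a tertiary hydroperoxide on a secondary mesylate (inversion gives C3 R); the hydroperoxide comes from inversion opening of a 2,2-disubstituted epoxide with H2O2 (gives C6).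
4. Stereocentres: C6 from (S)-2-methylglycidol; C2 and C3 from a Brown Z-crotylboration; the vinyl group becomes CO2Me and the CH2OH becomes the coupling aldehyde.
5. Ring order: the carbocycle is present from the first step; the 1,2-dioxane is the only ring built (step 14).

Assumption: commercial (S)-2-methylglycidol of at least 98% ee is used, and one-carbon sources (MeI, Me3SiCH2Li) are treated as reagents.

## Route

Step 1
Reactants: 1 cyclohexane-1,3-dione
Product: 2 2-methylcyclohexane-1,3-dione
Conditions: MeI, NaOH, H2O/dioxane, 65 °C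
Reagents that add atoms: iodomethane CI
Why: C-alkylation of the enolate of the acidic 1,3-diketone (SN2 on MeI) gives the 2-methyl dione, with no stereocentre formed.

Step 2
Reactants: 2 2-methylcyclohexane-1,3-dione
Product: 3 3-ethoxy-2-methylcyclohex-2-en-1-one
Conditions: EtOH, TsOH (cat.), toluene, reflux, Dean–Stark
Reagents that add atoms: ethanol CCO
Why: Acid-catalysed vinylogous esterification of the symmetric dione with azeotropic removal of water gives a single enol ether.

Step 3
Reactants: 3 3-ethoxy-2-methylcyclohex-2-en-1-one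
Product: 4 rac-3-ethoxy-2,6-dimethylcyclohex-2-en-1-one
Conditions: LiN(iPr)2, THF, −78 °C; MeI, −78 → 0 °C
Reagents that add atoms: iodomethane CI
Why: Stork–Danheiser kinetic deprotonation of the vinylogous ester occurs only at C6 and the enolate is methylated there; the new stereocentre is racemic and is erased in the next step.

Step 4
Reactants: 4 rac-3-ethoxy-2,6-dimethylcyclohex-2-en-1-one
Product: 5 3-ethoxy-2,6,6-trimethylcyclohex-2-en-1-one
Conditions: LiN(iPr)2, THF, −78 °C; MeI, DMPU, −78 °C → rt
Reagents that add atoms: iodomethane CI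
Why: A second Stork–Danheiser enolate alkylation at the same carbon installs the gem-dimethyl group next to the carbonyl that will become the side-chain-bearing ring carbon.

Step 5
Reactants: 5 3-ethoxy-2,6,6-trimethylcyclohex-2-en-1-one
Product: 7 1-ethoxy-2,4,4-trimethyl-3-methylidenecyclohex-1-ene, via lithium silylcarbinolate 6 (not isolated)
Conditions: Me3SiCH2Li, THF, −78 → 0 °C; then KOtBu (1.1 equiv), 0 → 45 °C
Reagents that add atoms: (trimethylsilyl)methyllithium C[Si](C)(C)C[Li]
Why: Peterson olefination, in which the small, strongly nucleophilic Me3SiCH2Li adds 1,2 to the hindered carbonyl and the potassium alkoxide then syn-eliminates silanolate to give the exocyclic methylene dienol ether regiospecifically.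

Step 6
Reactants: 7 1-ethoxy-2,4,4-trimethyl-3-methylidenecyclohex-1-ene
Product: 8 3-(bromomethyl)-2,4,4-trimethylcyclohex-2-en-1-one
Conditions: NBS, THF/H2O (4:1), 0 °C
Reagents that add atoms: N-bromosuccinimide O=C1CCC(=O)N1Br; water O
Why: Electrophilic γ-bromination of a 1-alkoxy-1,3-diene, where Br+ attacks the terminal CH2 and water hydrolyses the oxocarbenium ion to the transposed enone, places CH2Br on the ring carbon next to the gem-dimethyl group.

Step 7
Reactants: 8 3-(bromomethyl)-2,4,4-trimethylcyclohex-2-en-1-one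
Product: 9 dimethyl [(2,6,6-trimethyl-3-oxocyclohex-1-en-1-yl)methyl]phosphonate
Conditions: P(OMe)3, toluene, 100 °C
Reagents that add atoms: trimethyl phosphite COP(OC)OC
Why: Michaelis–Arbuzov reaction of the reactive allylic bromide gives the vinylogous keto phosphonate.

Step 8
Reactants: 10 (S)-2-methylglycidol, [(2S)-2-methyloxiran-2-yl]methanol
Product: 11 [(2R)-2-methyloxiran-2-yl]methyl 4-methylbenzenesulfonate
Conditions: TsCl, Et3N, DMAP (cat.), CH2Cl2, 0 °C
Reagents that add atoms: 4-toluenesulfonyl chloride Cc1ccc(cc1)S(Cl)(=O)=O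
Why: Sulfonylation of the primary alcohol leaves the quaternary stereocentre untouched (the descriptor changes to R only through CIP priorities).

Step 9
Reactants: 11 [(2R)-2-methyloxiran-2-yl]methyl 4-methylbenzenesulfonate; 12 allylmagnesium chloride
Product: 14 (2R)-2-(but-3-en-1-yl)-2-methyloxirane, via chloromagnesium alkoxide 13 (not isolated)
Conditions: CuI (5 mol %), THF, −40 °C; MeOH, −40 °C; then NaOH (aq), rt
Reagents that add atoms: none
Why: Copper-catalysed Grignard SN2 opening at the unhindered epoxide CH2 (the neopentyl-type tosylate is inert) followed by 3-exo-tet Williamson closure of the tertiary alkoxide onto CH2OTs relocates the epoxide without ever breaking the C–O bond at the stereocentre, so its configuration is retained.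

Step 10
Reactants: 14 (2R)-2-(but-3-en-1-yl)-2-methyloxirane
Product: 16 3-[(2R)-2-methyloxiran-2-yl]propanal, via ozonide 15 (not isolated)
Conditions: O3, CH2Cl2, −78 °C; then Me2S, −78 °C → rt
Reagents that add atoms: ozone [O-][O+]=O
Why: Ozonolysis with reductive work-up cleaves the terminal alkene to the aldehyde while the epoxide is inert to ozone and Me2S.

Step 11
Reactants: 16 3-[(2R)-2-methyloxiran-2-yl]propanal; 17 (Z)-but-2-ene
Product: 22 (3S,4S)-3-methyl-6-[(2R)-2-methyloxiran-2-yl]hex-1-en-4-ol, via Z-crotylpotassium 18 (not isolated), via methoxyborate complex 19 (not isolated), via Z-crotyldiisopinocampheylborane 20 (not isolated), via borinate ester 21 (not isolated)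
Conditions: nBuLi, KOtBu, THF, −78 → −45 °C; (+)-Ipc2BOMe [from (−)-α-pinene], −78 °C; BF3·OEt2, −78 °C; then 16, −78 °C, 4 h; NaOH, H2O2, 0 °C → rt
Reagents that add atoms: none
Why: Brown asymmetric crotylboration, in which the chair Zimmerman–Traxler transition state of the Z-crotylborane fixes the 3,4-syn relationship and the isopinocampheyl groups from (−)-α-pinene select the aldehyde face that gives (3S,4S), while the lithium tert-butoxide present ties up excess BF3 so the epoxide survives.

Step 12
Reactants: 22 (3S,4S)-3-methyl-6-[(2R)-2-methyloxiran-2-yl]hex-1-en-4-ol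
Product: 23 (3S,4S)-3-methyl-6-[(2R)-2-methyloxiran-2-yl]hex-1-en-4-yl methanesulfonate
Conditions: MsCl, Et3N, CH2Cl2, −20 → 0 °C
Reagents that add atoms: methanesulfonyl chloride CS(Cl)(=O)=O
Why: Mesylation under basic conditions activates C4–O with retention and removes the free hydroxyl before it can attack the epoxide to form a tetrahydrofuran.

Step 13
Reactants: 23 (3S,4S)-3-methyl-6-[(2R)-2-methyloxiran-2-yl]hex-1-en-4-yl methanesulfonate
Product: 24 (2S,5S,6S)-2-hydroperoxy-1-hydroxy-2,6-dimethyloct-7-en-5-yl methanesulfonate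
Conditions: H2O2 (anhydrous, in Et2O, 10 equiv), H3PMo12O40 (3 mol %), Et2O, rt
Reagents that add atoms: hydrogen peroxide OO
Why: Heteropolyacid-catalysed perhydrolysis of the 2,2-disubstituted epoxide, where H2O2 attacks the tertiary carbon in a borderline SN2 opening with inversion, gives the (S)-tertiary hydroperoxide while the mesylate and vinyl group are inert.

Step 14
Reactants: 24 (2S,5S,6S)-2-hydroperoxy-1-hydroxy-2,6-dimethyloct-7-en-5-yl methanesulfonate
Product: 25 [(3S,6R)-6-[(2S)-but-3-en-2-yl]-3-methyl-1,2-dioxan-3-yl]methanol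
Conditions: KOtBu (1.05 equiv), 18-crown-6, THF, 0 °C
Reagents that add atoms: none
Why: Intramolecular 6-exo-tet SN2 alkylation of the selectively deprotonated hydroperoxide (pKa about 12.5, an alpha-effect nucleophile and weak base) displaces the secondary mesylate with inversion, so the carbinol S centre becomes the ring R centre and the 1,2-dioxane is closed with the quaternary centre untouched.

Step 15
Reactants: 25 [(3S,6R)-6-[(2S)-but-3-en-2-yl]-3-methyl-1,2-dioxan-3-yl]methanol
Product: 27 (2R)-2-[(3R,6S)-6-(hydroxymethyl)-6-methyl-1,2-dioxan-3-yl]propanoic acid, via dioxanylpropanal 26 (not isolated)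
Conditions: O3, MeCN/H2O (9:1), 0 °C; then NaClO2, NaH2PO4, 0 °C → rt
Reagents that add atoms: ozone [O-][O+]=O; sodium chlorite [Na+].[O-]Cl=O
Why: Ozonolysis in wet acetonitrile gives the aldehyde directly and a Pinnick oxidation in the same pot (the H2O2 co-product scavenges hypochlorite) gives the acid under non-basic conditions that spare the dialkyl peroxide, the primary alcohol and the α-stereocentre.

Step 16
Reactants: 27 (2R)-2-[(3R,6S)-6-(hydroxymethyl)-6-methyl-1,2-dioxan-3-yl]propanoic acid
Product: 28 methyl (2R)-2-[(3R,6S)-6-(hydroxymethyl)-6-methyl-1,2-dioxan-3-yl]propanoate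
Conditions: Me3SiCHN2, toluene/MeOH (4:1), 0 °C
Reagents that add atoms: (trimethylsilyl)diazomethane C[Si](C)(C)C=[N+]=[N-]
Why: Diazoalkane esterification is neutral and so avoids epimerisation at C2 and retro-oxa-Michael opening of the β-peroxy ester.

Step 17
Reactants: 28 methyl (2R)-2-[(3R,6S)-6-(hydroxymethyl)-6-methyl-1,2-dioxan-3-yl]propanoate
Product: 29 methyl (2R)-2-[(3R,6S)-6-formyl-6-methyl-1,2-dioxan-3-yl]propanoate
Conditions: Dess–Martin periodinane, CH2Cl2, 0 °C → rt
Reagents that add atoms: none
Why: Dess–Martin oxidation under mild non-basic conditions gives the non-enolisable α-peroxy aldehyde without touching the O–O bond.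

Step 18
Reactants: 9 dimethyl [(2,6,6-trimethyl-3-oxocyclohex-1-en-1-yl)methyl]phosphonate; 29 methyl (2R)-2-[(3R,6S)-6-formyl-6-methyl-1,2-dioxan-3-yl]propanoate
Product: 30 methyl (2R)-2-[(3R,6S)-6-methyl-6-[(E)-2-(2,6,6-trimethyl-3-oxocyclohex-1-en-1-yl)ethenyl]-1,2-dioxan-3-yl]propanoate
Conditions: 9 (1.3 equiv), NaH (1.2 equiv), THF, 0 °C; then 29, −20 °C → rt
Reagents that add atoms: none
Why: Vinylogous Horner–Wadsworth–Emmons olefination, in which the stabilised anion of the γ-phosphono enone reacts at its phosphorus-bearing carbon with the non-enolisable aldehyde and is too weak a base to open the β-peroxy ester, joins the two fragments without affecting any stereocentre.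

Step 19
Reactants: 30 methyl (2R)-2-[(3R,6S)-6-methyl-6-[(E)-2-(2,6,6-trimethyl-3-oxocyclohex-1-en-1-yl)ethenyl]-1,2-dioxan-3-yl]propanoate
Product: 31 diacarperoxide A, methyl (2R)-2-[(3R,6R)-6-methyl-6-[2-(2,6,6-trimethyl-3-oxocyclohex-1-en-1-yl)ethyl]-1,2-dioxan-3-yl]propanoate
Conditions: KO2CN=NCO2K (large excess, in portions), AcOH, MeOH/CH2Cl2, 0 °C → rt
Reagents that add atoms: none
Why: Diimide reduction transfers H2 in a concerted syn fashion to the disubstituted alkene only, leaving the O–O bond, the tetrasubstituted enone and the ester intact, and the C6 descriptor changes from S to R purely through CIP priorities.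

## Compound list

1 | cyclohexane-1,3-dione | O=C1CCCC(=O)C1 | starting material
2 | 2-methylcyclohexane-1,3-dione | CC1C(=O)CCCC1=O | intermediate
3 | 3-ethoxy-2-methylcyclohex-2-en-1-one | CCOC1=C(C)C(=O)CCC1 | intermediate
4 | rac-3-ethoxy-2,6-dimethylcyclohex-2-en-1-one | CCOC1=C(C)C(=O)C(C)CC1 | intermediate
5 | 3-ethoxy-2,6,6-trimethylcyclohex-2-en-1-one | CCOC1=C(C)C(=O)C(C)(C)CC1 | intermediate
6 | lithium 3-ethoxy-2,6,6-trimethyl-1-[(trimethylsilyl)methyl]cyclohex-2-en-1-olate (racemic, formed in the flask) | CCOC1=C(C)C(O[Li])(C[Si](C)(C)C)C(C)(C)CC1 | intermediate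
7 | 1-ethoxy-2,4,4-trimethyl-3-methylidenecyclohex-1-ene | CCOC1=C(C)C(=C)C(C)(C)CC1 | intermediate
8 | 3-(bromomethyl)-2,4,4-trimethylcyclohex-2-en-1-one | BrCC1=C(C)C(=O)CCC1(C)C | intermediate
9 | dimethyl [(2,6,6-trimethyl-3-oxocyclohex-1-en-1-yl)methyl]phosphonate | COP(=O)(OC)CC1=C(C)C(=O)CCC1(C)C | intermediate
10 | (S)-2-methylglycidol, [(2S)-2-methyloxiran-2-yl]methanol | C[C@]1(CO)CO1 | starting material
11 | [(2R)-2-methyloxiran-2-yl]methyl 4-methylbenzenesulfonate | C[C@]1(COS(=O)(=O)c2ccc(C)cc2)CO1 | intermediate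
12 | allylmagnesium chloride | C=CC[Mg]Cl | starting material
13 | chloromagnesium (2R)-2-methyl-1-[(4-methylbenzenesulfonyl)oxy]hex-5-en-2-olate (formed in the flask) | C[C@](O[Mg]Cl)(COS(=O)(=O)c1ccc(C)cc1)CCC=C | intermediate
14 | (2R)-2-(but-3-en-1-yl)-2-methyloxirane | C[C@@]1(CCC=C)CO1 | intermediate
15 | 3-{2-[(2R)-2-methyloxiran-2-yl]ethyl}-1,2,4-trioxolane (ozonide, formed in the flask) | C[C@@]1(CCC2OCOO2)CO1 | intermediate
16 | 3-[(2R)-2-methyloxiran-2-yl]propanal | C[C@@]1(CCC=O)CO1 | intermediate
17 | (Z)-but-2-ene | C/C=C\C | starting material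
18 | (Z)-but-2-en-1-ylpotassium (formed in the flask) | C/C=C\C[K] | intermediate
19 | potassium (Z)-but-2-en-1-yl(methoxy)bis(isopinocampheyl)borate, Ipc from (−)-α-pinene (formed in the flask) | [K+].C/C=C\C[B-](OC)([C@H]1C[C@H]2C[C@@H]([C@@H]1C)C2(C)C)[C@H]1C[C@H]2C[C@@H]([C@@H]1C)C2(C)C | intermediate
20 | (Z)-but-2-en-1-ylbis(isopinocampheyl)borane, Ipc from (−)-α-pinene (formed in the flask) | C/C=C\CB([C@H]1C[C@H]2C[C@@H]([C@@H]1C)C2(C)C)[C@H]1C[C@H]2C[C@@H]([C@@H]1C)C2(C)C | intermediate
21 | (3S,4S)-3-methyl-6-[(2R)-2-methyloxiran-2-yl]hex-1-en-4-yl bis(isopinocampheyl)borinate (formed in the flask) | C=C[C@H](C)[C@@H](OB([C@H]1C[C@H]2C[C@@H]([C@@H]1C)C2(C)C)[C@H]1C[C@H]2C[C@@H]([C@@H]1C)C2(C)C)CC[C@]1(C)CO1 | intermediate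
22 | (3S,4S)-3-methyl-6-[(2R)-2-methyloxiran-2-yl]hex-1-en-4-ol | C=C[C@H](C)[C@@H](O)CC[C@]1(C)CO1 | intermediate
23 | (3S,4S)-3-methyl-6-[(2R)-2-methyloxiran-2-yl]hex-1-en-4-yl methanesulfonate | C=C[C@H](C)[C@@H](OS(C)(=O)=O)CC[C@]1(C)CO1 | intermediate
24 | (2S,5S,6S)-2-hydroperoxy-1-hydroxy-2,6-dimethyloct-7-en-5-yl methanesulfonate | C=C[C@H](C)[C@@H](OS(C)(=O)=O)CC[C@](C)(OO)CO | intermediate
25 | [(3S,6R)-6-[(2S)-but-3-en-2-yl]-3-methyl-1,2-dioxan-3-yl]methanol | C=C[C@H](C)[C@H]1CC[C@@](C)(CO)OO1 | intermediate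
26 | (2R)-2-[(3R,6S)-6-(hydroxymethyl)-6-methyl-1,2-dioxan-3-yl]propanal (formed in the flask) | O=C[C@H](C)[C@H]1CC[C@@](C)(CO)OO1 | intermediate
27 | (2R)-2-[(3R,6S)-6-(hydroxymethyl)-6-methyl-1,2-dioxan-3-yl]propanoic acid | OC(=O)[C@H](C)[C@H]1CC[C@@](C)(CO)OO1 | intermediate
28 | methyl (2R)-2-[(3R,6S)-6-(hydroxymethyl)-6-methyl-1,2-dioxan-3-yl]propanoate | COC(=O)[C@H](C)[C@H]1CC[C@@](C)(CO)OO1 | intermediate
29 | methyl (2R)-2-[(3R,6S)-6-formyl-6-methyl-1,2-dioxan-3-yl]propanoate | COC(=O)[C@H](C)[C@H]1CC[C@@](C)(C=O)OO1 | intermediate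
30 | methyl (2R)-2-[(3R,6S)-6-methyl-6-[(E)-2-(2,6,6-trimethyl-3-oxocyclohex-1-en-1-yl)ethenyl]-1,2-dioxan-3-yl]propanoate | COC(=O)[C@H](C)[C@H]1CC[C@@](C)(/C=C/C2=C(C)C(=O)CCC2(C)C)OO1 | intermediate
31 | diacarperoxide A, methyl (2R)-2-[(3R,6R)-6-methyl-6-[2-(2,6,6-trimethyl-3-oxocyclohex-1-en-1-yl)ethyl]-1,2-dioxan-3-yl]propanoate | COC(=O)[C@H](C)[C@H]1CC[C@@](C)(CCC2=C(C)C(=O)CCC2(C)C)OO1 | target

## Step count and risks

Total step count: 19. Longest linear sequence: 12 steps (steps 8–19, from 10). The ring branch is steps 1–7 and joins at step 18.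

Steps most likely to fail:

Step 14 (dioxane closure). The secondary mesylate carries a branched neighbour, so E2 elimination to the diene or base-induced Kornblum–DeLaMare cleavage of the product could outrun the 6-exo SN2. The fallback replaces SN2 closure by an oxa-Michael closure; it sets out from 16 and comes back at 28, bypassing steps 11–16. Wittig reaction of 16 with Ph3P=C(CH3)CO2CH3 in CH2Cl2 gives methyl (2E)-2-methyl-5-[(2R)-2-methyloxiran-2-yl]pent-2-enoate F2. Perhydrolysis under the conditions of step 13 gives methyl (2E,6S)-6-hydroperoxy-7-hydroxy-2,6-dimethylhept-2-enoate F3. Catalytic Et2NH in CF3CH2OH then closes the ring by 6-exo conjugate addition of the hydroperoxide. C6 is still fixed by the epoxide opening, but C2 and C3 are now set only by substrate control, so the (2R,3R,6S) isomer 28 must be separated chromatographically from its C2/C3 diastereomers.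

Step 13 (perhydrolysis). SN1 character at the tertiary carbon would erode C6, and Meinwald rearrangement or diol formation could compete. The fallback reverses the order of the two C–O bond formations; it sets out from 23 and comes back at 25. Intermolecular displacement of the mesylate with KOH and 30% H2O2 in MeOH at 0 °C (inversion at the carbinol carbon) gives (3S,4R)-4-hydroperoxy-3-methyl-6-[(2R)-2-methyloxiran-2-yl]hex-1-ene F1. Catalytic camphorsulfonic acid in CH2Cl2 then drives a 6-exo opening of the epoxide at its tertiary carbon by the tethered hydroperoxide, again with inversion. Both centres are inverted in the same sense as in the main route, and the intramolecular opening is more reliably stereospecific; the price is a low-yielding intermolecular displacement.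

Step 18 (fragment union). Both partners are hindered (a quaternary α-peroxy aldehyde and a carbanion flanked by a fully substituted ring carbon), and any free base could open the β-peroxy ester. The fallback replaces the basic olefination by a Lewis-acid aldol and dehydration; it sets out from 7 and 29 and comes back at 30. Dienol ether 7 adds through its terminal CH2 to aldehyde 29 with BF3·OEt2 in CH2Cl2 at −78 °C (vinylogous Mukaiyama-type aldol, aqueous work-up). This gives methyl (2R)-2-[(3R,6S)-6-[1-hydroxy-2-(2,6,6-trimethyl-3-oxocyclohex-1-en-1-yl)ethyl]-6-methyl-1,2-dioxan-3-yl]propanoate F4 as a mixture of carbinol epimers. Dehydration with Burgess reagent in toluene at 50 °C toward the activated ring-CH2 then gives 30.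

Further compounds
F1 | step 13 | (3S,4R)-4-hydroperoxy-3-methyl-6-[(2R)-2-methyloxiran-2-yl]hex-1-ene | C=C[C@H](C)[C@H](OO)CC[C@]1(C)CO1
F2 | step 14 | methyl (2E)-2-methyl-5-[(2R)-2-methyloxiran-2-yl]pent-2-enoate | COC(=O)/C(C)=C/CC[C@]1(C)CO1
F3 | step 14 | methyl (2E,6S)-6-hydroperoxy-7-hydroxy-2,6-dimethylhept-2-enoate | COC(=O)/C(C)=C/CC[C@](C)(OO)CO
F4 | step 18 | methyl (2R)-2-[(3R,6S)-6-[1-hydroxy-2-(2,6,6-trimethyl-3-oxocyclohex-1-en-1-yl)ethyl]-6-methyl-1,2-dioxan-3-yl]propanoate (carbinol epimers) | COC(=O)[C@H](C)[C@H]1CC[C@@](C)(C(O)CC2=C(C)C(=O)CCC2(C)C)OO1
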